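The retrosynthesis traces the C7=C7a bond, the C5 methoxy group and the C4=C5–C6=O enone back to a saturated C4 ketone. It then cuts O1–C2, C2–C3 and C3a–C7a in one operation, followed by C3a–C4 (carbonyl addition) and C3=C3a (Wittig).
Enabling feature: the oxolane O1–C2–C3–C3a–C7a carries three contiguous stereocentres (C2, C3, C3a) and shares quaternary C3a and C7a with the carbocycle C3a–C4–C5–C6–C7–C7a. An aryl aldehyde and a 1-alkenylcyclopentane-1,2-diol leave exactly this pattern after a Prins cyclisation ended by a pinacol shift.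
Forward: a chiral-pool cyclopentane is joined to a Z-alkenyl metal, and one step then closes the oxolane and grows the five-membered carbocycle to six. The carbocycle is finally re-oxidised: oxygen is moved from C4 to C6, methoxy is put on C5, and C7=C7a is made last.
Stereochemistry: the only imported centre is the carbinol carbon that becomes C7a. It selects the chair in which the E-oxocarbenium ion sets C2, the Z-alkene sets C3 and the suprafacial shift sets C3a, and it is erased in the last step.

Key step: step 6

Assumption: benzofuran numbering (O1, C2, C3, C3a, C4–C7, C7a) is used for all bicyclic compounds and for the atoms that become these positions. The transient centres at C4, C5 and C6 are drawn for reaction on the convex face (cis to H-7a), and their configuration does not affect the target because all of them end up sp2.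

Step 1
Reactants: 1 (1R,2R)-cyclopentane-1,2-diol
Product: 2 (1R,2R)-2-[(tert-butyldimethylsilyl)oxy]cyclopentan-1-ol
Conditions: NaH (1.0 equiv), THF, 0 °C to rt; TBSCl (1.0 equiv)
Reagents that add atoms: tert-butyldimethylsilyl chloride, CC(C)(C)[Si](C)(C)Cl
Why: Monosilylation through the sparingly soluble monosodium alkoxide stops after one silyl transfer, and because the diol is C2-symmetric its two hydroxyl groups are homotopic, so either one gives the same single enantiomer and no new stereocentre arises.

Step 2
Reactants: 2 (1R,2R)-2-[(tert-butyldimethylsilyl)oxy]cyclopentan-1-ol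
Product: 3 (2R)-2-[(tert-butyldimethylsilyl)oxy]cyclopentan-1-one
Conditions: Dess–Martin periodinane, CH2Cl2, 0 °C to rt
Reagents that add atoms: none
Why: Dess–Martin oxidation works under neutral, non-enolising conditions, so the free carbinol becomes the ketone while the silyloxy-bearing centre (future C7a) keeps its R configuration.

Step 3
Reactants: 4 (but-3-en-1-yl)triphenylphosphonium bromide; 5 acetaldehyde
Product: 9 (2Z)-3-iodohexa-2,5-diene, via phosphorus ylide 6 (not isolated), via iodophosphonium iodide 7 (not isolated), via iodo ylide 8 (not isolated)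
Conditions: n-BuLi, THF, 0 °C; I2, −78 °C; NaN(SiMe3)2, −78 to −20 °C; 5, −78 °C to rt
Reagents that add atoms: iodine, II
Why: In this Stork–Zhao-type iodo-olefination ylide 6 is iodinated to salt 7, deprotonation gives iodo ylide 8, and its kinetically controlled Wittig reaction with an unbranched aldehyde places the aldehyde residue cis to iodine, which is the geometry (methyl cis to the future carbinol carbon) that the key step needs.

Step 4
Reactants: 9 (2Z)-3-iodohexa-2,5-diene; 3 (2R)-2-[(tert-butyldimethylsilyl)oxy]cyclopentan-1-one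
Product: 12 (1R,2R)-2-[(tert-butyldimethylsilyl)oxy]-1-[(2Z)-hexa-2,5-dien-3-yl]cyclopentan-1-ol, via dienyllithium 10 (not isolated), via dienylcerium dichloride 11 (not isolated)
Conditions: 9, t-BuLi (2.0 equiv), Et2O, −78 °C; CeCl3, THF, −78 °C; 3, −78 °C; aq NH4Cl
Reagents that add atoms: none
Why: Iodine–lithium exchange keeps the alkene geometry, transmetalation to the weakly basic organocerium reagent suppresses enolisation (and hence racemisation) of 3, and the 1,2-addition takes place on the ketone face anti to the bulky silyloxy group, which sets the tertiary carbinol centre as the cis-diol derivative.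

Step 5
Reactants: 12 (1R,2R)-2-[(tert-butyldimethylsilyl)oxy]-1-[(2Z)-hexa-2,5-dien-3-yl]cyclopentan-1-ol
Product: 13 (1R,2R)-1-[(2Z)-hexa-2,5-dien-3-yl]cyclopentane-1,2-diol (cis-diol; alkene methyl cis to the carbinol carbon)
Conditions: n-Bu4NF, THF, 0 °C to rt
Reagents that add atoms: none
Why: Fluoride-mediated desilylation, driven by Si–F bond formation, is mild enough to leave the acid-sensitive tertiary allylic alcohol and the skipped diene untouched and affects no stereocentre.

Step 6
Reactants: 13 (1R,2R)-1-[(2Z)-hexa-2,5-dien-3-yl]cyclopentane-1,2-diol; 14 3,4,5-trimethoxybenzaldehyde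
Product: 18 (2R,3S,3aR,7aR)-3a-allyl-3-methyl-2-(3,4,5-trimethoxyphenyl)hexahydro-1-benzofuran-4(2H)-one, via dioxolane acetal 15 (not isolated), via oxocarbenium ion 16 (not isolated), via oxanyl cation 17 (not isolated)
Conditions: p-TsOH·H2O (cat.), 4 Å MS, CH2Cl2, rt; then SnCl4 (promoter, 1.1 equiv), −78 to −30 °C; cold aq NaHCO3 quench
Reagents that add atoms: none
Why: Acid-catalysed condensation gives the cis-fused dioxolane 15, which SnCl4 opens reversibly; only the ion on the secondary oxygen (16) has the alkene within reach, because the isomeric ion on the tertiary allylic oxygen could close nothing larger than a four-membered ring, so the regiochemistry of ionisation corrects itself. The trisubstituted alkene attacks C2 of E-configured 16 in a 6-endo-trig Prins closure through a chair (C2–C3 bond) to give the tertiary oxan-4-yl cation 17, and the ring bond from the carbinol carbon to C7a then shifts to C3a (C3a–C7a bond), a pinacol step that contracts the transient oxane to the oxolane by 1,2-shift and, in the same event, enlarges the cyclopentane to the cyclohexanone. The closest known reaction is the pinacol-terminated Prins cyclisation used as a ring-enlarging tetrahydrofuran annulation of 1-alkenylcycloalkane-1,2-diols with aldehydes. C2 is set by the E-oxocarbenium geometry (aryl equatorial), C3 by the Z-alkene (the methyl cis to the carbinol carbon becomes axial and hence cis to aryl), and C3a by the suprafacial shift, which leaves the acyl carbon C4 on the face of aryl and methyl, pushes allyl to the opposite face and gives the cis ring fusion; C7a migrates with retention and, because the cyclopentane can span the chair only through two equatorial bonds, decides which of the two mirror-image chairs is used. Chemoselectivity over the terminal vinyl group rests on the higher nucleophilicity of the trisubstituted alkene and on ring size (six against seven or eight), and the oxygen-assisted C–C shift has to outrun hydride migration from the allylic CH2 next to the cation, which its intramolecular alignment should ensure. Low temperature and a cold basic quench protect the kinetic 2,3-cis product against reopening of the benzylic C2–O1 bond.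

Step 7
Reactants: 18 (2R,3S,3aR,7aR)-3a-allyl-3-methyl-2-(3,4,5-trimethoxyphenyl)hexahydro-1-benzofuran-4(2H)-one
Product: 21 (2R,3S,3aR,7aR)-3a-allyl-3-methyl-2-(3,4,5-trimethoxyphenyl)-3,3a,7,7a-tetrahydro-1-benzofuran-4(2H)-one, via lithium enolate 19 (not isolated), via C5 sulfilimine 20 (not isolated)
Conditions: LiN(i-Pr)2, THF, −78 °C; PhS(Cl)=N-t-Bu, −78 °C
Reagents that add atoms: none
Why: In this Mukaiyama one-pot dehydrogenation 18 can enolise only towards C5 because C3a is quaternary, enolate 19 attacks the sulfur of the sulfinimidoyl chloride, and sulfilimine 20 collapses at low temperature by intramolecular syn elimination of a C6 hydrogen, conditions that leave the allyl group, the aryl ring and all four stereocentres alone.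

Step 8
Reactants: 21 (2R,3S,3aR,7aR)-3a-allyl-3-methyl-2-(3,4,5-trimethoxyphenyl)-3,3a,7,7a-tetrahydro-1-benzofuran-4(2H)-one
Product: 22 5,6-epoxide of 21 (3a-allyl-5,6-epoxy-3-methyl-2-(3,4,5-trimethoxyphenyl)hexahydro-1-benzofuran-4(2H)-one; epoxide oxygen cis to H-7a and allyl)
Conditions: 30% aq H2O2, NaOH (0.2 equiv), MeOH, 0 °C
Reagents that add atoms: hydrogen peroxide, OO
Why: In this Weitz–Scheffer epoxidation hydroperoxide adds only to the electron-poor C5=C6 bond (the allyl group is inert to a nucleophilic oxidant) and should do so from the convex face cis to H-7a, and both new centres are transient because C5 becomes sp2 in step 9 and C6 in step 11.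

Step 9
Reactants: 22 5,6-epoxy-4-ketone
Product: 24 (2R,3S,3aR,6R,7aR)-3a-allyl-3-methyl-2-(3,4,5-trimethoxyphenyl)-2,3,3a,6,7,7a-hexahydro-1-benzofuran-6-ol (hydroxyl cis to H-7a), via epoxy hydrazone 23 (not isolated)
Conditions: N2H4·H2O, AcOH (cat.), degassed MeOH, Ar, 0 °C to rt
Reagents that add atoms: none
Why: In the Wharton transposition hydrazone 23 opens the epoxide and loses N2, which moves the alkene to C4=C5 and leaves the oxygen on C6 with its configuration retained, while exclusion of air prevents diimide formation and so protects the allyl group.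

Step 10
Reactants: 24 allylic alcohol (4-en-6-ol)
Product: 25 4,5-epoxide of 24 (3a-allyl-4,5-epoxy-3-methyl-2-(3,4,5-trimethoxyphenyl)octahydro-1-benzofuran-6-ol; epoxide oxygen cis to the 6-hydroxyl, H-7a and allyl)
Conditions: VO(acac)2 (5 mol %), t-BuOOH (decane), CH2Cl2, 0 °C to rt
Reagents that add atoms: tert-butyl hydroperoxide, CC(C)(C)OO
Why: Vanadium-catalysed hydroxyl-directed epoxidation delivers oxygen to C4=C5 syn to the C6 hydroxyl and ignores the undirected allyl alkene, and epoxidising at the alcohol level avoids exposing a free 4-en-6-one to base, whose retro-oxa-Michael opening would give a dienone with two identical arms and so erase C3a.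

Step 11
Reactants: 25 4,5-epoxy-6-ol
Product: 26 3a-allyl-4,5-epoxy-3-methyl-2-(3,4,5-trimethoxyphenyl)hexahydro-1-benzofuran-6(2H)-one (epoxide oxygen cis to H-7a and allyl; C2, C3, C3a, C7a as in 24)
Conditions: Dess–Martin periodinane, CH2Cl2, 0 °C to rt
Reagents that add atoms: none
Why: Dess–Martin oxidation converts the secondary alcohol into the ketone under neutral conditions that neither open the epoxide nor trigger β-elimination of O1.

Step 12
Reactants: 26 4,5-epoxy-6-ketone
Product: 28 (2R,3S,3aS,7aR)-3a-allyl-5-methoxy-3-methyl-2-(3,4,5-trimethoxyphenyl)-3,3a,7,7a-tetrahydro-1-benzofuran-6(2H)-one, via hydroxy methoxy ketone 27 (not isolated)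
Conditions: NaOMe (2 equiv), MeOH, rt to 50 °C
Reagents that add atoms: sodium methoxide, [Na+].[O-]C
Why: This is the base-mediated conversion of an α,β-epoxy ketone into an α-methoxy enone, as practised on 4,5-epoxy-3-keto steroids, in which methoxide attacks the carbonyl-activated C5 by SN2 rather than the neopentyl C4 to give 27, E1cB loss of the C4 hydroxyl follows, and reversible retro-oxa-Michael opening of O1–C7a should do no harm because the two arms on C3a now differ and the alkoxide returns to the more electrophilic, unsubstituted C7a.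

Step 13
Reactants: 28 (2R,3S,3aS,7aR)-3a-allyl-5-methoxy-3-methyl-2-(3,4,5-trimethoxyphenyl)-3,3a,7,7a-tetrahydro-1-benzofuran-6(2H)-one
Product: 31 (2R,3S,3aS)-3a-allyl-5-methoxy-3-methyl-2-(3,4,5-trimethoxyphenyl)-3,3a-dihydro-1-benzofuran-6(2H)-one, via lithium dienolate 29 (not isolated), via C7 sulfilimine 30 (not isolated)
Conditions: LiN(i-Pr)2, THF, −78 °C; PhS(Cl)=N-t-Bu, −78 °C
Reagents that add atoms: none
Why: In this second Mukaiyama dehydrogenation 28 has acidic hydrogens only at C7, dienolate 29 should be sulfenylated anti to the C7a–O1 bond and therefore syn to H-7a, and the syn elimination of 30 at −78 °C forms the C7=C7a vinylogous ester without heating the Cope-prone 3a-allyl dienone, removing the C7a centre and leaving 2R,3S,3aS.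

Compound list
1 | (1R,2R)-cyclopentane-1,2-diol | O[C@@H]1CCC[C@H]1O | starting material
2 | (1R,2R)-2-[(tert-butyldimethylsilyl)oxy]cyclopentan-1-ol | O[C@@H]1CCC[C@H]1O[Si](C)(C)C(C)(C)C | intermediate
3 | (2R)-2-[(tert-butyldimethylsilyl)oxy]cyclopentan-1-one | O=C1CCC[C@H]1O[Si](C)(C)C(C)(C)C | intermediate
4 | (but-3-en-1-yl)triphenylphosphonium bromide | C=CCC[P+](c1ccccc1)(c1ccccc1)c1ccccc1.[Br-] | starting material
5 | acetaldehyde | CC=O | starting material
6 | (but-3-en-1-ylidene)triphenylphosphorane | C=CCC=P(c1ccccc1)(c1ccccc1)c1ccccc1 | intermediate (not isolated)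
7 | (1-iodobut-3-en-1-yl)triphenylphosphonium iodide (racemic) | C=CCC(I)[P+](c1ccccc1)(c1ccccc1)c1ccccc1.[I-] | intermediate (not isolated)
8 | (1-iodobut-3-en-1-ylidene)triphenylphosphorane | C=CCC(I)=P(c1ccccc1)(c1ccccc1)c1ccccc1 | intermediate (not isolated)
9 | (2Z)-3-iodohexa-2,5-diene (methyl cis to iodine) | C=CC/C(I)=C/C | intermediate
10 | hexa-2,5-dien-3-yllithium (methyl cis to lithium) | C=CC/C([Li])=C/C | intermediate (not isolated)
11 | dichloro(hexa-2,5-dien-3-yl)cerium (methyl cis to cerium) | C=CC/C([Ce](Cl)Cl)=C/C | intermediate (not isolated)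
12 | (1R,2R)-2-[(tert-butyldimethylsilyl)oxy]-1-[(2Z)-hexa-2,5-dien-3-yl]cyclopentan-1-ol | C=CC/C(=C/C)[C@]1(O)CCC[C@H]1O[Si](C)(C)C(C)(C)C | intermediate
13 | (1R,2R)-1-[(2Z)-hexa-2,5-dien-3-yl]cyclopentane-1,2-diol | C=CC/C(=C/C)[C@]1(O)CCC[C@H]1O | intermediate (precursor of the key step)
14 | 3,4,5-trimethoxybenzaldehyde | COc1cc(C=O)cc(OC)c1OC | starting material
15 | cis-fused 2-(3,4,5-trimethoxyphenyl)-1,3-dioxolane acetal of 13 (both epimers at the acetal carbon) | C=CC/C(=C/C)[C@]12CCC[C@H]1OC(c1cc(OC)c(OC)c(OC)c1)O2 | intermediate (not isolated)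
16 | E-oxocarbenium ion on the secondary oxygen (tertiary oxygen, tin-bound in the flask, drawn as OH) | C=CC/C(=C/C)[C@]1(O)CCC[C@H]1/[O+]=C/c1cc(OC)c(OC)c(OC)c1 | intermediate (not isolated)
17 | tertiary oxan-4-yl cation, charge at C3a, aryl equatorial, methyl axial, trans-fused to the cyclopentane | C=CC[C+]1[C@H](C)[C@H](c2cc(OC)c(OC)c(OC)c2)O[C@@H]2CCC[C@@]12O | intermediate (not isolated)
18 | (2R,3S,3aR,7aR)-3a-allyl-3-methyl-2-(3,4,5-trimethoxyphenyl)hexahydro-1-benzofuran-4(2H)-one | C=CC[C@]12C(=O)CCC[C@H]1O[C@@H](c1cc(OC)c(OC)c(OC)c1)[C@H]2C | intermediate (product of the key step)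
19 | lithium C4–C5 enolate of 18 | C=CC[C@]12C(O[Li])=CCC[C@H]1O[C@@H](c1cc(OC)c(OC)c(OC)c1)[C@H]2C | intermediate (not isolated)
20 | 5-(N-tert-butyl-S-phenylsulfinimidoyl) derivative of 18 (sulfur cis to H-7a, mixture at sulfur) | C=CC[C@]12C(=O)[C@H](S(=NC(C)(C)C)c3ccccc3)CC[C@H]1O[C@@H](c1cc(OC)c(OC)c(OC)c1)[C@H]2C | intermediate (not isolated)
21 | (2R,3S,3aR,7aR)-3a-allyl-3-methyl-2-(3,4,5-trimethoxyphenyl)-3,3a,7,7a-tetrahydro-1-benzofuran-4(2H)-one | C=CC[C@]12C(=O)C=CC[C@H]1O[C@@H](c1cc(OC)c(OC)c(OC)c1)[C@H]2C | intermediate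
22 | 5,6-epoxy-4-ketone (epoxide oxygen cis to H-7a and allyl) | C=CC[C@]12C(=O)[C@@H]3O[C@@H]3C[C@H]1O[C@@H](c1cc(OC)c(OC)c(OC)c1)[C@H]2C | intermediate
23 | hydrazone of 22 | C=CC[C@]12C(=NN)[C@@H]3O[C@@H]3C[C@H]1O[C@@H](c1cc(OC)c(OC)c(OC)c1)[C@H]2C | intermediate (not isolated)
24 | (2R,3S,3aR,6R,7aR)-3a-allyl-3-methyl-2-(3,4,5-trimethoxyphenyl)-2,3,3a,6,7,7a-hexahydro-1-benzofuran-6-ol | C=CC[C@]12C=C[C@H](O)C[C@H]1O[C@@H](c1cc(OC)c(OC)c(OC)c1)[C@H]2C | intermediate
25 | 4,5-epoxy-6-ol (epoxide oxygen and hydroxyl cis to H-7a and allyl) | C=CC[C@]12[C@@H]3O[C@@H]3[C@H](O)C[C@H]1O[C@@H](c1cc(OC)c(OC)c(OC)c1)[C@H]2C | intermediate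
26 | 4,5-epoxy-6-ketone (epoxide oxygen cis to H-7a and allyl) | C=CC[C@]12[C@@H]3O[C@@H]3C(=O)C[C@H]1O[C@@H](c1cc(OC)c(OC)c(OC)c1)[C@H]2C | intermediate
27 | 4-hydroxy-5-methoxy-6-ketone (hydroxyl cis to H-7a, methoxy trans to it) | C=CC[C@]12[C@H](O)[C@@H](OC)C(=O)C[C@H]1O[C@@H](c1cc(OC)c(OC)c(OC)c1)[C@H]2C | intermediate (not isolated)
28 | (2R,3S,3aS,7aR)-3a-allyl-5-methoxy-3-methyl-2-(3,4,5-trimethoxyphenyl)-3,3a,7,7a-tetrahydro-1-benzofuran-6(2H)-one | C=CC[C@]12C=C(OC)C(=O)C[C@H]1O[C@@H](c1cc(OC)c(OC)c(OC)c1)[C@H]2C | intermediate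
29 | lithium C6–C7 dienolate of 28 | C=CC[C@]12C=C(OC)C(O[Li])=C[C@H]1O[C@@H](c1cc(OC)c(OC)c(OC)c1)[C@H]2C | intermediate (not isolated)
30 | 7-(N-tert-butyl-S-phenylsulfinimidoyl) derivative of 28 (sulfur cis to H-7a, mixture at sulfur) | C=CC[C@]12C=C(OC)C(=O)[C@H](S(=NC(C)(C)C)c3ccccc3)[C@H]1O[C@@H](c1cc(OC)c(OC)c(OC)c1)[C@H]2C | intermediate (not isolated)
31 | (2R,3S,3aS)-3a-allyl-5-methoxy-3-methyl-2-(3,4,5-trimethoxyphenyl)-3,3a-dihydro-1-benzofuran-6(2H)-one (CNP0197140.1) | C=CC[C@]12C=C(OC)C(=O)C=C1O[C@@H](c1cc(OC)c(OC)c(OC)c1)[C@H]2C | target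

Total step count: 13.
Longest linear sequence: 12 steps (1 to 31 through steps 1, 2 and 4–13). Step 3 is a one-step side branch.

Steps most likely to fail

Step 6. Three processes threaten this step.
- The tertiary allylic alcohol may ionise under protic conditions before the acetal has formed.
- A boat-like closure that avoids the axial methyl group may erode the kinetic 2,3-cis relation.
- The benzylic C2–O1 bond may reopen reversibly under a full equivalent of Lewis acid.

The fallback keeps the same bond set but generates the oxocarbenium ion without any Brønsted acid and ends the shift on a silylated oxygen. Diol 13 is persilylated with N-(trimethylsilyl)imidazole in CH2Cl2 to the bis(trimethylsilyl) ether F1. F1 is combined with 14 and catalytic Me3SiOTf in CH2Cl2 at −78 °C (Noyori-type acetalisation conditions). Acetal 15 should form and ionise in the cold, loss of the silyl group from the tertiary oxygen terminates the pinacol shift and regenerates the catalyst, and the route is rejoined at 18.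

Step 9. Hydrazone formation may be slow at the C4 carbonyl, which is flanked by quaternary C3a. Attack of hydrazine on the epoxide or diimide reduction of the allyl group could then take over. The fallback is the radical version of the same transposition.
- From 22, NaBH4 and CeCl3·7H2O in MeOH should give the epoxy alcohol F2, and either C4 epimer serves.
- 1,1'-Thiocarbonyldiimidazole with DMAP converts it into the thiocarbonylimidazolide F3.
- n-Bu3SnH with AIBN in refluxing benzene generates the C4 radical.

This radical opens the adjacent epoxide faster than it can engage the allyl group, which offers only three- or four-membered closures. The C6 alkoxyl radical is reduced by the stannane, and the route is rejoined at 24.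

Step 12. O1 may be lost by β-elimination from the C6/C7 enolate (retro-oxa-Michael), and the freed C2 alkoxide may then capture the epoxide. Both would compete with a slow bimolecular attack of methoxide at the hindered C5. The fallback changes the order of events so that O1 is locked into a vinylogous ester before any methoxide is used.
- From 26, kinetic enolisation with LiN(i-Pr)2 in the presence of Me3SiCl (internal quench, THF, −78 °C) should give the trimethylsilyl dienol ether F4.
- Saegusa–Ito oxidation with Pd(OAc)2 in MeCN gives the epoxy dienone F5.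
- NaOMe in MeOH then opens the epoxide at C5 to the hydroxy methoxy dienone F6, which dehydrates in the flask.

This replaces steps 12 and 13, and the route is rejoined at 31.

Further compounds
F1 | step 6 | (1R,2R)-1-[(2Z)-hexa-2,5-dien-3-yl]-1,2-bis[(trimethylsilyl)oxy]cyclopentane | C=CC/C(=C/C)[C@]1(O[Si](C)(C)C)CCC[C@H]1O[Si](C)(C)C
F2 | step 9 | 5,6-epoxy-4-ol from reduction of 22 (mixture of C4 epimers) | C=CC[C@]12C(O)[C@@H]3O[C@@H]3C[C@H]1O[C@@H](c1cc(OC)c(OC)c(OC)c1)[C@H]2C
F3 | step 9 | O-(imidazol-1-ylthiocarbonyl) derivative of F2 | C=CC[C@]12C(OC(=S)n3ccnc3)[C@@H]3O[C@@H]3C[C@H]1O[C@@H](c1cc(OC)c(OC)c(OC)c1)[C@H]2C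
F4 | step 12 | C6–C7 trimethylsilyl enol ether of 26 | C=CC[C@]12[C@@H]3O[C@@H]3C(O[Si](C)(C)C)=C[C@H]1O[C@@H](c1cc(OC)c(OC)c(OC)c1)[C@H]2C
F5 | step 12 | 3a-allyl-4,5-epoxy-3-methyl-2-(3,4,5-trimethoxyphenyl)-3,3a,4,5-tetrahydro-1-benzofuran-6(2H)-one | C=CC[C@]12[C@@H]3O[C@@H]3C(=O)C=C1O[C@@H](c1cc(OC)c(OC)c(OC)c1)[C@H]2C
F6 | step 12 | 4-hydroxy-5-methoxy derivative from opening of F5 (not isolated) | C=CC[C@]12[C@H](O)[C@@H](OC)C(=O)C=C1O[C@@H](c1cc(OC)c(OC)c(OC)c1)[C@H]2C
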